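The runs come from a simulation with made-up constants; noise was put on by code.

Late in the noon run, at 4.00 h, the readings show 6% intermediate and 13% target, so 81.0% of the substrate charged stands in neither, and you should look for intermediate in this flask early.

- noon: substrate 0.48 M; second nucleophile 0.50 equiv; solid first nucleophile 1.5 equiv; run made earlier
- flask: substrate 0.32 M; second nucleophile 0.500 equiv; solid first nucleophile 1.50 equiv; time 20 h

- noon (time / h: intermediate / %, target / %): 0.833: 30, 2; 1.50: 20, 1; 2.50: 5, 6; 3.00: 9, 12; 4.00: 6, 13

(each reading ± 2 percentage points)

- the numbers in the tables scatter with a standard deviation of 2 percentage points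
- at the start none of the solid first nucleophile is in solution

- time, not beyond 20 h, at which the flask holds most intermediate
- the amount of intermediate, in percent of the substrate charged, at that time
- the first time at which intermediate reaches 19%, in the same percent

1. Start from the beginning of the flask: I take it that each second nucleophile removes one intermediate, with second nucleophile the limiting reagent of that capture, so the ceiling C, one minus the equivalents of second nucleophile, is 50.0% of the substrate charged, as at noon, whose charge was 0.50 equiv.

2. Now come back from the later readings: noon intermediate falls from 30% at 0.833 h to 20% at 1.50 h, a reading of 0.608 h⁻¹, and run back to the start this gives 49.8%, close to C, though one comes from the charge and the other from readings with scatter.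

3. Joining the two ends, my own reckoning puts the peak of this flask before 0.833 h, between 30% and C, so sample early.

4. The forecast differs, with a later peak at 1.2 h holding 28% and 0.6 h for reaching 19%, and it warns that “one early point defines it poorly”.

    substrate → intermediate (k = 0.00231 s⁻¹)
    first nucleophile + intermediate → target (k = 0.0528 L mol⁻¹ s⁻¹)
    second nucleophile + intermediate → other capture product (k = 0.198 L mol⁻¹ s⁻¹)
    intermediate → side product (k = 1.77 × 10⁻⁴ s⁻¹)
    solid first nucleophile ⇌ first nucleophile, rate k5*(cs5 - [first nucleophile]) while solid is left; crystals form when [first nucleophile] > cs5 (solubility = 14.0 mM, k = 3.48 × 10⁻⁴ s⁻¹)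

This flask peaks at 0.401 h with 38.2%, below C at 0.764 of it, and reaches 19% at 0.139 h; at the peak, second nucleophile stands at 0% and other capture product at 50.0%. The neighbouring flask, charged with 0.120 equiv of second nucleophile, has a C of 88.0%, ends with 12.0% other capture product, and peaks at 69.4%, which is 0.789 of its C.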